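**Retrosynthetic overview**

1. The route rests on the trans C4–C5 oxirane of the ten-membered ring B (methyl on C4, H on C5). It is an E C4=C5 alkene in masked form whose C4 carries the methyl and the C3 methylene, so it maps onto an (E)-alkenyl iodide at C4 and a primary borane at C3.
2. Target 38 ⇐ 36 (outer-face epoxidation, then C1 desilylation) ⇐ 34 (C13 PMB ether exchanged for acetate) ⇐ 32 by C3–C4 B-alkyl Suzuki–Miyaura ring closure (9-BBN on the C2=C3 vinyl, then palladium).
3. 32 ⇐ butenolide aldehyde 18 + Z-alkenylmagnesium 26 (C8–C9 bond); C8 is reset by oxidation and CBS reduction, then tiglate. 26 comes from acrolein by ethynylation, anti-carbomagnesiation/iodination and lipase resolution (C1).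
4. 18 ⇐ ynoate 8 (C6 from asymmetric propiolate addition to (E)-3-iodobut-2-enal 5) by syn-carbocupration (vinyl = C8), alkoxymethylation (C13), acid lactonisation and cleavage of the vinyl group.
5. Ring order: butenolide ring A (step 10), ten-membered ring B (step 20), oxirane ring C (step 23).

Key step: step 20

Assumption: steps 5, 14 and 18 are drawn with their usual empirical sense of induction (in step 18 the tetrasubstituted butenolide carbon C7 is taken as the large group); should a sense prove opposite, the antipodal ligand or catalyst is used (for the lipase, the acetate is methanolysed instead of the residual alcohol being kept), with no other change.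

Germacrane numbering is used for the macrocycles (C14 = methyl on C10, C15 = methyl on C4).

**Route**

Step 1
Reactants: 1 ethyl but-2-ynoate
Product: 2 ethyl (2E)-3-(tributylstannyl)but-2-enoate
Conditions: Bu3SnH, LiN(i-Pr)2, THF, 0 °C; CuBr·SMe2, −78 °C; then 1, MeOH, −78 °C
Reagents that add atoms: tributyltin hydride CCCC[SnH](CCCC)CCCC
Why: Stannylcupration of the ynoate is a kinetically controlled syn-addition when methanol is present at −78 °C, so tin should end up on C3 trans to the ester (E), which fixes the later C4=C5 geometry.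

Step 2
Reactants: 2 ethyl (2E)-3-(tributylstannyl)but-2-enoate
Product: 3 (2E)-3-(tributylstannyl)but-2-en-1-ol
Conditions: i-Bu2AlH, CH2Cl2, −78 °C
Reagents that add atoms: none
Why: Hydride reduction of the conjugated ester with the aluminium hydride goes 1,2 to the allylic alcohol and leaves the alkenylstannane alone.

Step 3
Reactants: 3 (2E)-3-(tributylstannyl)but-2-en-1-ol
Product: 4 (2E)-3-iodobut-2-en-1-ol
Conditions: I2, CH2Cl2, 0 °C
Reagents that add atoms: iodine II
Why: Iododestannylation is an ipso electrophilic substitution that proceeds with retention of alkene geometry.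

Step 4
Reactants: 4 (2E)-3-iodobut-2-en-1-ol
Product: 5 (2E)-3-iodobut-2-enal
Conditions: MnO2, CH2Cl2, rt; filtered and used as a solution
Reagents that add atoms: none
Why: Allylic oxidation with MnO2 is neutral and should neither isomerise nor eliminate the β-iodo enal.

Step 5
Reactants: 5 (2E)-3-iodobut-2-enal; 6 methyl propiolate
Product: 8 methyl (4R,5E)-4-hydroxy-6-iodohept-5-en-2-ynoate, via alkynylzinc 7 (not isolated)
Conditions: 6, Me2Zn, (S,S)-ProPhenol (2,6-bis{[(2S)-2-(hydroxydiphenylmethyl)pyrrolidin-1-yl]methyl}-4-methylphenol, 20 mol %), Ph3PO (40 mol %), toluene, 0 °C; then 5, 4 °C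
Reagents that add atoms: none
Why: Catalytic asymmetric alkynylation: the zinc acetylide of the propiolate adds 1,2 to the enal inside the dinuclear zinc–ProPhenol pocket, which sets the C6 carbinol (4R here) under catalyst control.

Step 6
Reactants: 8 methyl (4R,5E)-4-hydroxy-6-iodohept-5-en-2-ynoate
Product: 9 methyl (4R,5E)-6-iodo-4-[(triethylsilyl)oxy]hept-5-en-2-ynoate
Conditions: TESOTf, 2,6-lutidine, CH2Cl2, −78 °C
Reagents that add atoms: triethylsilyl trifluoromethanesulfonate CC[Si](CC)(CC)OS(=O)(=O)C(F)(F)F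
Why: Silylation with the triflate and a hindered base is fast at low temperature and avoids amine-induced isomerisation of the γ-hydroxy ynoate.

Step 7
Reactants: 10 4-methoxybenzyl alcohol
Product: 11 1-methoxy-4-{[(methylsulfanyl)methoxy]methyl}benzene
Conditions: NaH, NaI (cat.), ClCH2SMe, DME, 0 °C → rt
Reagents that add atoms: chloromethyl methyl sulfide CSCCl
Why: Williamson etherification of the sodium alkoxide with the iodide-activated chloromethyl sulfide gives the methylthiomethyl ether.

Step 8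
Reactants: 11 1-methoxy-4-{[(methylsulfanyl)methoxy]methyl}benzene
Product: 12 1-[(chloromethoxy)methyl]-4-methoxybenzene
Conditions: SO2Cl2, CH2Cl2, −78 °C; volatiles removed, used at once
Reagents that add atoms: sulfuryl chloride O=S(=O)(Cl)Cl
Why: Chlorinolysis of the O,S-acetal at sulfur is the standard entry to chloromethyl ethers and spares the electron-rich arene at −78 °C.

Step 9
Reactants: 9 methyl (4R,5E)-6-iodo-4-[(triethylsilyl)oxy]hept-5-en-2-ynoate; 12 1-[(chloromethoxy)methyl]-4-methoxybenzene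
Product: 14 methyl (2Z,4R,5E)-3-ethenyl-6-iodo-2-{[(4-methoxybenzyl)oxy]methyl}-4-[(triethylsilyl)oxy]hepta-2,5-dienoate, via alkenylcopper adduct 13 (not isolated)
Conditions: CH2=CHMgBr, CuBr·SMe2, THF, −78 °C; 9, −78 °C; then 12, −78 → −30 °C
Reagents that add atoms: vinylmagnesium bromide C=C[Mg]Br
Why: Tandem carbocupration–alkylation: syn-addition of vinylcopper puts vinyl (C8) on C7 and copper on C11 cis to it, and the configurationally stable alkenylcopper should be alkylated with retention by the reactive chloromethyl ether (C13), so the ester ends up cis to the C6 carbinol as lactonisation requires.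

Step 10
Reactants: 14 methyl (2Z,4R,5E)-3-ethenyl-6-iodo-2-{[(4-methoxybenzyl)oxy]methyl}-4-[(triethylsilyl)oxy]hepta-2,5-dienoate
Product: 16 (5R)-4-ethenyl-5-[(1E)-2-iodoprop-1-en-1-yl]-3-{[(4-methoxybenzyl)oxy]methyl}furan-2(5H)-one, via hydroxy ester 15 (not isolated)
Conditions: CSA (camphor-10-sulfonic acid, cat.), MeOH/CH2Cl2, 0 °C → rt
Reagents that add atoms: none
Why: Acid-catalysed desilylation–lactonisation: methanolysis frees the γ-hydroxyl, which is held cis to the ester on the tetrasubstituted alkene and closes ring A, and acid is used instead of base so that C6 is not epimerised.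

Step 11
Reactants: 16 (5R)-4-ethenyl-5-[(1E)-2-iodoprop-1-en-1-yl]-3-{[(4-methoxybenzyl)oxy]methyl}furan-2(5H)-one
Product: 18 (2R)-2-[(1E)-2-iodoprop-1-en-1-yl]-4-{[(4-methoxybenzyl)oxy]methyl}-5-oxo-2,5-dihydrofuran-3-carbaldehyde, via diol 17 (not isolated)
Conditions: OsO4 (cat.), NaIO4, 2,6-lutidine, dioxane/H2O, rt
Reagents that add atoms: osmium tetroxide O=[Os](=O)(=O)=O; sodium periodate [Na+].[O-]I(=O)(=O)=O
Why: Lemieux–Johnson oxidation: OsO4 should dihydroxylate the monosubstituted, least hindered alkene in preference to the iodine-bearing trisubstituted and the electron-poor tetrasubstituted alkenes, and periodate cleaves the diol to the C8 aldehyde.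

Step 12
Reactants: 19 acrolein
Product: 20 (±)-pent-1-en-4-yn-3-ol
Conditions: HC≡CMgBr, THF, −78 → 0 °C
Reagents that add atoms: ethynylmagnesium bromide C#C[Mg]Br
Why: Grignard 1,2-addition of the alkynyl reagent to the enal at low temperature gives the vinyl ethynyl carbinol.

Step 13
Reactants: 20 (±)-pent-1-en-4-yn-3-ol
Product: 22 (±)-(1Z)-1-iodo-2-methylpenta-1,4-dien-3-ol, via oxamagnesacycle 21 (not isolated)
Conditions: MeMgBr, CuI (cat.), THF, −20 °C → rt; then I2, −78 → 0 °C
Reagents that add atoms: methylmagnesium bromide C[Mg]Br; iodine II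
Why: Copper-catalysed hydroxyl-directed anti-carbomagnesiation delivers methyl to the alkyne carbon next to the carbinol and leaves magnesium on the terminal carbon in a five-membered chelate cis to the carbinol, so iodinolysis with retention should give only the Z-iodide.

Step 14
Reactants: 22 (±)-(1Z)-1-iodo-2-methylpenta-1,4-dien-3-ol
Product: 23 (3S,1Z)-1-iodo-2-methylpenta-1,4-dien-3-ol
Conditions: Burkholderia cepacia lipase (Amano PS), vinyl acetate, MTBE, 30 °C, stopped just past half conversion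
Reagents that add atoms: none
Why: Enzymatic kinetic resolution by acyl transfer: by the empirical size rule (small vinyl, large iodoalkenyl) the 3R alcohol should be acetylated faster, so the 3S alcohol, which carries the C1 configuration, is recovered.

Step 15
Reactants: 23 (3S,1Z)-1-iodo-2-methylpenta-1,4-dien-3-ol
Product: 24 tert-butyl{[(3S,1Z)-1-iodo-2-methylpenta-1,4-dien-3-yl]oxy}dimethylsilane
Conditions: TBSCl, imidazole, DMF, rt
Reagents that add atoms: tert-butyldimethylsilyl chloride CC(C)(C)[Si](C)(C)Cl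
Why: Imidazole-mediated silylation of the secondary alcohol is neutral enough for the bis-allylic carbinol.

Step 16
Reactants: 24 tert-butyl{[(3S,1Z)-1-iodo-2-methylpenta-1,4-dien-3-yl]oxy}dimethylsilane; 18 (2R)-2-[(1E)-2-iodoprop-1-en-1-yl]-4-{[(4-methoxybenzyl)oxy]methyl}-5-oxo-2,5-dihydrofuran-3-carbaldehyde
Product: 27 (5R)-4-[(2Z,4S)-4-[(tert-butyldimethylsilyl)oxy]-1-hydroxy-3-methylhexa-2,5-dien-1-yl]-5-[(1E)-2-iodoprop-1-en-1-yl]-3-{[(4-methoxybenzyl)oxy]methyl}furan-2(5H)-one (both C8 epimers), via alkenyllithium 25 (not isolated), via alkenylmagnesium bromide 26 (not isolated)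
Conditions: 24, t-BuLi, Et2O, −78 °C; MgBr2·OEt2, −78 °C; then 18 in THF, −78 °C
Reagents that add atoms: none
Why: Halogen–metal exchange with retention of the Z geometry, transmetalation to the less basic Grignard reagent (in ether at −78 °C, before 1,4-silyl migration can set in) and 1,2-addition to the aldehyde, which is far more electrophilic than the lactone; the exchange is run in a separate flask so the C4 iodide of 18 never meets t-BuLi, and no control at C8 is needed because the next two steps reset it.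

Step 17
Reactants: 27 C8-epimeric alcohols
Product: 28 (5R)-4-[(2Z,4S)-4-[(tert-butyldimethylsilyl)oxy]-3-methylhexa-2,5-dienoyl]-5-[(1E)-2-iodoprop-1-en-1-yl]-3-{[(4-methoxybenzyl)oxy]methyl}furan-2(5H)-one
Conditions: Dess–Martin periodinane, NaHCO3, CH2Cl2, 0 °C
Reagents that add atoms: none
Why: Dess–Martin oxidation of the doubly allylic alcohol is fast under buffered, non-basic conditions, which should keep the Z-enone and C6 intact and converge both epimers on one ketone.

Step 18
Reactants: 28 C8 ketone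
Product: 29 (5R)-4-[(1S,2Z,4S)-4-[(tert-butyldimethylsilyl)oxy]-1-hydroxy-3-methylhexa-2,5-dien-1-yl]-5-[(1E)-2-iodoprop-1-en-1-yl]-3-{[(4-methoxybenzyl)oxy]methyl}furan-2(5H)-one
Conditions: (R)-2-methyl-CBS-oxazaborolidine ((3aR)-1-methyl-3,3-diphenyltetrahydro-1H,3H-pyrrolo[1,2-c][1,3,2]oxazaborole), catecholborane, toluene, −78 °C
Reagents that add atoms: none
Why: Corey–Bakshi–Shibata reduction with catecholborane should give clean 1,2-reduction at −78 °C (no hydroboration of the vinyl group), the catalyst delivering hydride to the face that gives 8S when the tetrasubstituted C7 acts as the large group.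

Step 19
Reactants: 29 (8S)-alcohol; 30 tiglic acid
Product: 32 (1S,2Z,4S)-4-[(tert-butyldimethylsilyl)oxy]-1-[(2R)-2-[(1E)-2-iodoprop-1-en-1-yl]-4-{[(4-methoxybenzyl)oxy]methyl}-5-oxo-2,5-dihydrofuran-3-yl]-3-methylhexa-2,5-dien-1-yl (2E)-2-methylbut-2-enoate, via mixed anhydride 31 (not isolated)
Conditions: 30, 2,4,6-trichlorobenzoyl chloride, Et3N, toluene, rt; then 29, DMAP (4-(dimethylamino)pyridine), 0 °C → rt
Reagents that add atoms: none
Why: Yamaguchi esterification: DMAP attacks the less hindered tigloyl carbonyl of the mixed anhydride and the acylpyridinium acylates the hindered secondary alcohol with retention at C8.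

Step 20
Reactants: 32 tiglate bearing the C2=C3 vinyl group and the C4 (E)-alkenyl iodide
Product: 34 (1S,6R,8S,4E,9Z)-1-[(tert-butyldimethylsilyl)oxy]-13-[(4-methoxybenzyl)oxy]-8-[(2E)-2-methylbut-2-enoyloxy]germacra-4,7(11),9-trien-12,6-olide, via B-alkyl-9-BBN borane 33 (not isolated)
Conditions: 9-BBN dimer, THF, 0 °C → rt; then slow addition to PdCl2(dppf)·CH2Cl2 (20 mol %), AsPh3 (20 mol %), Cs2CO3, DMF/THF/H2O, rt, 1–2 mM final concentration
Reagents that add atoms: none
Why: 9-BBN adds anti-Markovnikov only to the monosubstituted C2=C3 alkene (the trisubstituted, conjugated and iodinated alkenes are far slower), zerovalent palladium then inserts into the C4–I bond, the base-activated primary alkylborane transmetalates to divalent palladium, and reductive elimination forms C3–C4. The closest known reaction type is the B-alkyl Suzuki–Miyaura macrocyclisation under high dilution. Ring B (ten-membered) closes through an eleven-membered alkyl(alkenyl)palladacycle by C(sp3)–C(sp2) reductive elimination, which dppf favours over β-hydride elimination. No stereocentre is formed, and the E geometry of C4=C5 is carried over from the alkenyl iodide because oxidative addition and reductive elimination both proceed with retention. The step needs selectivity for C–I over the allylic C–O bonds at C6, C8 and C13 and configurational stability at C6: oxidative addition into the alkenyl iodide at room temperature should be much faster than ionisation of esters flanked by tri- and tetrasubstituted alkenes, C13 is kept as a PMB ether (no leaving group for a C6-deprotonated furanolate to expel and nothing for aqueous carbonate to hydrolyse), and a mild base at room temperature limits deprotonation of C6–H. The Z C9=C10 alkene and the planar butenolide fold the chain so that C3 and C4 can meet, and slow addition keeps the borane dilute enough to disfavour oligomers.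

Step 21
Reactants: 34 macrocyclic PMB ether
Product: 35 (1S,6R,8S,4E,9Z)-1-[(tert-butyldimethylsilyl)oxy]-13-hydroxy-8-[(2E)-2-methylbut-2-enoyloxy]germacra-4,7(11),9-trien-12,6-olide
Conditions: DDQ, CH2Cl2/pH 7 buffer, 0 °C
Reagents that add atoms: none
Why: Oxidative PMB cleavage by hydride abstraction and hydrolysis should leave the silyl ether, the esters and the alkenes (all allylic-oxygenated or conjugated, hence electron-poor) untouched.

Step 22
Reactants: 35 C13 alcohol
Product: 36 (1S,6R,8S,4E,9Z)-13-acetoxy-1-[(tert-butyldimethylsilyl)oxy]-8-[(2E)-2-methylbut-2-enoyloxy]germacra-4,7(11),9-trien-12,6-olide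
Conditions: Ac2O, pyridine, DMAP (cat.), CH2Cl2, 0 °C
Reagents that add atoms: acetic anhydride CC(=O)OC(C)=O
Why: Acetylation of the primary allylic alcohol is fast under weakly basic conditions, faster than tiglate migration from C8 or enolisation at C6.

Step 23
Reactants: 36 C13 acetate
Product: 37 (1S,4R,5R,6S,8S,9Z)-13-acetoxy-1-[(tert-butyldimethylsilyl)oxy]-4,5-epoxy-8-[(2E)-2-methylbut-2-enoyloxy]germacra-7(11),9-dien-12,6-olide
Conditions: dimethyldioxirane (acetone solution), CH2Cl2, −30 → 0 °C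
Reagents that add atoms: dimethyldioxirane CC1(C)OO1
Why: Electrophilic epoxidation with the dioxirane should pick the only alkene that is unconjugated and carries a single allylic oxygen; A(1,3) strain with C15 places C6–H in the plane of the E C4=C5 bond, the ring chain covers the inner face, and the oxidant adds from the outer face syn to the C6–O bond, which corresponds to 4R,5R.

Step 24
Reactants: 37 epoxy silyl ether
Product: 38 (1S,4R,5R,6S,8S,9Z)-13-acetoxy-4,5-epoxy-1-hydroxy-8-[(2E)-2-methylbut-2-enoyloxy]germacra-7(11),9-dien-12,6-olide (target)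
Conditions: HF·pyridine, pyridine, THF, 0 °C → rt
Reagents that add atoms: none
Why: Fluoride desilylation with pyridine-buffered HF·pyridine cleaves the secondary allylic silyl ether under conditions that should be mild enough for the trisubstituted oxirane (deactivated by the adjacent C6–O), the esters and the butenolide.

**Compound list**

1 | ethyl but-2-ynoate | CC#CC(=O)OCC | starting material
2 | ethyl (2E)-3-(tributylstannyl)but-2-enoate | CCOC(=O)/C=C(\C)[Sn](CCCC)(CCCC)CCCC | intermediate
3 | (2E)-3-(tributylstannyl)but-2-en-1-ol | OC/C=C(\C)[Sn](CCCC)(CCCC)CCCC | intermediate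
4 | (2E)-3-iodobut-2-en-1-ol | OC/C=C(\C)I | intermediate
5 | (2E)-3-iodobut-2-enal | O=C/C=C(\C)I | intermediate
6 | methyl propiolate | C#CC(=O)OC | starting material
7 | methyl 3-(methylzincio)prop-2-ynoate (formed in the flask) | C[Zn]C#CC(=O)OC | intermediate
8 | methyl (4R,5E)-4-hydroxy-6-iodohept-5-en-2-ynoate | COC(=O)C#C[C@H](O)/C=C(\C)I | intermediate
9 | methyl (4R,5E)-6-iodo-4-[(triethylsilyl)oxy]hept-5-en-2-ynoate | COC(=O)C#C[C@H](O[Si](CC)(CC)CC)/C=C(\C)I | intermediate
10 | 4-methoxybenzyl alcohol | COc1ccc(CO)cc1 | starting material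
11 | 1-methoxy-4-{[(methylsulfanyl)methoxy]methyl}benzene | COc1ccc(COCSC)cc1 | intermediate
12 | 1-[(chloromethoxy)methyl]-4-methoxybenzene | COc1ccc(COCCl)cc1 | intermediate
13 | methyl (2E,4R,5E)-2-cuprio-3-ethenyl-6-iodo-4-[(triethylsilyl)oxy]hepta-2,5-dienoate (formed in the flask) | COC(=O)/C([Cu])=C(/C=C)[C@H](O[Si](CC)(CC)CC)/C=C(\C)I | intermediate
14 | methyl (2Z,4R,5E)-3-ethenyl-6-iodo-2-{[(4-methoxybenzyl)oxy]methyl}-4-[(triethylsilyl)oxy]hepta-2,5-dienoate | COC(=O)/C(COCc1ccc(OC)cc1)=C(/C=C)[C@H](O[Si](CC)(CC)CC)/C=C(\C)I | intermediate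
15 | methyl (2Z,4R,5E)-3-ethenyl-4-hydroxy-6-iodo-2-{[(4-methoxybenzyl)oxy]methyl}hepta-2,5-dienoate (formed in the flask) | COC(=O)/C(COCc1ccc(OC)cc1)=C(/C=C)[C@H](O)/C=C(\C)I | intermediate
16 | (5R)-4-ethenyl-5-[(1E)-2-iodoprop-1-en-1-yl]-3-{[(4-methoxybenzyl)oxy]methyl}furan-2(5H)-one | C=CC1=C(COCc2ccc(OC)cc2)C(=O)O[C@@H]1/C=C(\C)I | intermediate
17 | (5R)-4-(1,2-dihydroxyethyl)-5-[(1E)-2-iodoprop-1-en-1-yl]-3-{[(4-methoxybenzyl)oxy]methyl}furan-2(5H)-one, both carbinol epimers (formed in the flask) | OCC(O)C1=C(COCc2ccc(OC)cc2)C(=O)O[C@@H]1/C=C(\C)I | intermediate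
18 | (2R)-2-[(1E)-2-iodoprop-1-en-1-yl]-4-{[(4-methoxybenzyl)oxy]methyl}-5-oxo-2,5-dihydrofuran-3-carbaldehyde | O=CC1=C(COCc2ccc(OC)cc2)C(=O)O[C@@H]1/C=C(\C)I | intermediate
19 | acrolein | C=CC=O | starting material
20 | (±)-pent-1-en-4-yn-3-ol | C=CC(O)C#C | intermediate
21 | 5-ethenyl-4-methyl-2,5-dihydro-1,2-oxamagnesole, racemic (formed in the flask) | C=CC1O[Mg]C=C1C | intermediate
22 | (±)-(1Z)-1-iodo-2-methylpenta-1,4-dien-3-ol | C=CC(O)/C(C)=C\I | intermediate
23 | (3S,1Z)-1-iodo-2-methylpenta-1,4-dien-3-ol | C=C[C@H](O)/C(C)=C\I | intermediate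
24 | tert-butyl{[(3S,1Z)-1-iodo-2-methylpenta-1,4-dien-3-yl]oxy}dimethylsilane | C=C[C@H](O[Si](C)(C)C(C)(C)C)/C(C)=C\I | intermediate
25 | [(1Z,3S)-3-[(tert-butyldimethylsilyl)oxy]-2-methylpenta-1,4-dien-1-yl]lithium (formed in the flask) | C=C[C@H](O[Si](C)(C)C(C)(C)C)/C(C)=C\[Li] | intermediate
26 | [(1Z,3S)-3-[(tert-butyldimethylsilyl)oxy]-2-methylpenta-1,4-dien-1-yl]magnesium bromide (formed in the flask) | C=C[C@H](O[Si](C)(C)C(C)(C)C)/C(C)=C\[Mg]Br | intermediate
27 | (5R)-4-[(2Z,4S)-4-[(tert-butyldimethylsilyl)oxy]-1-hydroxy-3-methylhexa-2,5-dien-1-yl]-5-[(1E)-2-iodoprop-1-en-1-yl]-3-{[(4-methoxybenzyl)oxy]methyl}furan-2(5H)-one, both C8 epimers | OC(/C=C(/C)[C@@H](O[Si](C)(C)C(C)(C)C)C=C)C1=C(COCc2ccc(OC)cc2)C(=O)O[C@@H]1/C=C(\C)I | intermediate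
28 | (5R)-4-[(2Z,4S)-4-[(tert-butyldimethylsilyl)oxy]-3-methylhexa-2,5-dienoyl]-5-[(1E)-2-iodoprop-1-en-1-yl]-3-{[(4-methoxybenzyl)oxy]methyl}furan-2(5H)-one | O=C(/C=C(/C)[C@@H](O[Si](C)(C)C(C)(C)C)C=C)C1=C(COCc2ccc(OC)cc2)C(=O)O[C@@H]1/C=C(\C)I | intermediate
29 | (5R)-4-[(1S,2Z,4S)-4-[(tert-butyldimethylsilyl)oxy]-1-hydroxy-3-methylhexa-2,5-dien-1-yl]-5-[(1E)-2-iodoprop-1-en-1-yl]-3-{[(4-methoxybenzyl)oxy]methyl}furan-2(5H)-one | O[C@@H](/C=C(/C)[C@@H](O[Si](C)(C)C(C)(C)C)C=C)C1=C(COCc2ccc(OC)cc2)C(=O)O[C@@H]1/C=C(\C)I | intermediate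
30 | tiglic acid | C/C=C(\C)C(=O)O | starting material
31 | (2E)-2-methylbut-2-enoic 2,4,6-trichlorobenzoic anhydride (formed in the flask) | C/C=C(\C)C(=O)OC(=O)c1c(Cl)cc(Cl)cc1Cl | intermediate
32 | (1S,2Z,4S)-4-[(tert-butyldimethylsilyl)oxy]-1-[(2R)-2-[(1E)-2-iodoprop-1-en-1-yl]-4-{[(4-methoxybenzyl)oxy]methyl}-5-oxo-2,5-dihydrofuran-3-yl]-3-methylhexa-2,5-dien-1-yl (2E)-2-methylbut-2-enoate | C/C=C(\C)C(=O)O[C@@H](/C=C(/C)[C@@H](O[Si](C)(C)C(C)(C)C)C=C)C1=C(COCc2ccc(OC)cc2)C(=O)O[C@@H]1/C=C(\C)I | intermediate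
33 | B-alkyl-9-BBN borane of 32, boron on C3 (formed in the flask) | C/C=C(\C)C(=O)O[C@@H](/C=C(/C)[C@@H](O[Si](C)(C)C(C)(C)C)CCB1C2CCCC1CCC2)C1=C(COCc2ccc(OC)cc2)C(=O)O[C@@H]1/C=C(\C)I | intermediate
34 | (1S,6R,8S,4E,9Z)-1-[(tert-butyldimethylsilyl)oxy]-13-[(4-methoxybenzyl)oxy]-8-[(2E)-2-methylbut-2-enoyloxy]germacra-4,7(11),9-trien-12,6-olide | C/C=C(\C)C(=O)O[C@H]1/C=C(/C)[C@@H](O[Si](C)(C)C(C)(C)C)CC/C(C)=C/[C@H]2OC(=O)C(COCc3ccc(OC)cc3)=C12 | intermediate
35 | (1S,6R,8S,4E,9Z)-1-[(tert-butyldimethylsilyl)oxy]-13-hydroxy-8-[(2E)-2-methylbut-2-enoyloxy]germacra-4,7(11),9-trien-12,6-olide | C/C=C(\C)C(=O)O[C@H]1/C=C(/C)[C@@H](O[Si](C)(C)C(C)(C)C)CC/C(C)=C/[C@H]2OC(=O)C(CO)=C12 | intermediate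
36 | (1S,6R,8S,4E,9Z)-13-acetoxy-1-[(tert-butyldimethylsilyl)oxy]-8-[(2E)-2-methylbut-2-enoyloxy]germacra-4,7(11),9-trien-12,6-olide | C/C=C(\C)C(=O)O[C@H]1/C=C(/C)[C@@H](O[Si](C)(C)C(C)(C)C)CC/C(C)=C/[C@H]2OC(=O)C(COC(C)=O)=C12 | intermediate
37 | (1S,4R,5R,6S,8S,9Z)-13-acetoxy-1-[(tert-butyldimethylsilyl)oxy]-4,5-epoxy-8-[(2E)-2-methylbut-2-enoyloxy]germacra-7(11),9-dien-12,6-olide | C/C=C(\C)C(=O)O[C@H]1/C=C(/C)[C@@H](O[Si](C)(C)C(C)(C)C)CC[C@@]2(C)O[C@@H]2[C@H]2OC(=O)C(COC(C)=O)=C12 | intermediate
38 | (1S,4R,5R,6S,8S,9Z)-13-acetoxy-4,5-epoxy-1-hydroxy-8-[(2E)-2-methylbut-2-enoyloxy]germacra-7(11),9-dien-12,6-olide | C/C=C(\C)C(=O)O[C@H]1/C=C(/C)[C@@H](O)CC[C@@]2(C)O[C@@H]2[C@H]2OC(=O)C(COC(C)=O)=C12 | target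

**Totals and risks**

Total step count: 24. Longest linear sequence: 18 (steps 1–6, 9–11, 16–24).

Steps most likely to fail:

Step 20 (ring closure). Intermolecular coupling may outpace closure of the strained ten-membered ring, or aqueous carbonate may deprotonate C6–H before transmetalation occurs. The fallback closes the same C3–C4 bond without base through an organozinc. It sets out from 32: hydroboration to 33 and oxidation with NaBO3·4H2O should give the C3 primary alcohol of 32, F1; I2, PPh3 and imidazole convert it into the C3 primary iodide, F2; zinc dust with LiCl in THF inserts into the alkyl C–I bond only and gives the C3 alkylzinc iodide, F3, which is cyclised by Negishi coupling (Pd2(dba)3, SPhos, THF, high dilution). It returns to the route at 34.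

Step 9 (carbocupration–alkoxymethylation). The α-ester alkenylcopper may be alkylated only at temperatures where it equilibrates with the allenoate, so that alkene geometry is lost and part of the material cannot lactonise. The fallback replaces the alkylation by an aldol capture. It sets out from 9: the same carbocupration is followed at −78 °C by monomeric formaldehyde with Et2AlCl to give methyl (2Z,4R,5E)-3-ethenyl-2-(hydroxymethyl)-6-iodo-4-[(triethylsilyl)oxy]hepta-2,5-dienoate, F4, which is etherified with 4-methoxybenzyl trichloroacetimidate and catalytic CSA. It returns to the route at 14.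

Step 18 (ketone reduction). Facial discrimination between two alkenyl groups of similar size may be poor, and 1,4-reduction or Z to E isomerisation of the cross-conjugated ketone may compete. The fallback avoids the ketone. It sets out from 27: the C8 epimers are separated by chromatography; the 8S epimer is 29, and the (8R)-epimer of 29, F5, is esterified with tiglic acid 30 under Mitsunobu conditions (PPh3, DIAD, toluene, 0 °C) with inversion at C8. It returns to the route at 29 and 32.

**Further compounds**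

F1 | step 20 | (1S,2Z,4S)-4-[(tert-butyldimethylsilyl)oxy]-6-hydroxy-1-[(2R)-2-[(1E)-2-iodoprop-1-en-1-yl]-4-{[(4-methoxybenzyl)oxy]methyl}-5-oxo-2,5-dihydrofuran-3-yl]-3-methylhex-2-en-1-yl (2E)-2-methylbut-2-enoate | C/C=C(\C)C(=O)O[C@@H](/C=C(/C)[C@@H](O[Si](C)(C)C(C)(C)C)CCO)C1=C(COCc2ccc(OC)cc2)C(=O)O[C@@H]1/C=C(\C)I
F2 | step 20 | (1S,2Z,4S)-4-[(tert-butyldimethylsilyl)oxy]-6-iodo-1-[(2R)-2-[(1E)-2-iodoprop-1-en-1-yl]-4-{[(4-methoxybenzyl)oxy]methyl}-5-oxo-2,5-dihydrofuran-3-yl]-3-methylhex-2-en-1-yl (2E)-2-methylbut-2-enoate | C/C=C(\C)C(=O)O[C@@H](/C=C(/C)[C@@H](O[Si](C)(C)C(C)(C)C)CCI)C1=C(COCc2ccc(OC)cc2)C(=O)O[C@@H]1/C=C(\C)I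
F3 | step 20 | alkylzinc iodide from F2 (zinc on C3) | C/C=C(\C)C(=O)O[C@@H](/C=C(/C)[C@@H](O[Si](C)(C)C(C)(C)C)CC[Zn]I)C1=C(COCc2ccc(OC)cc2)C(=O)O[C@@H]1/C=C(\C)I
F4 | step 9 | methyl (2Z,4R,5E)-3-ethenyl-2-(hydroxymethyl)-6-iodo-4-[(triethylsilyl)oxy]hepta-2,5-dienoate | COC(=O)/C(CO)=C(/C=C)[C@H](O[Si](CC)(CC)CC)/C=C(\C)I
F5 | step 18 | (5R)-4-[(1R,2Z,4S)-4-[(tert-butyldimethylsilyl)oxy]-1-hydroxy-3-methylhexa-2,5-dien-1-yl]-5-[(1E)-2-iodoprop-1-en-1-yl]-3-{[(4-methoxybenzyl)oxy]methyl}furan-2(5H)-one | O[C@H](/C=C(/C)[C@@H](O[Si](C)(C)C(C)(C)C)C=C)C1=C(COCc2ccc(OC)cc2)C(=O)O[C@@H]1/C=C(\C)I
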